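Numbering used throughout: tetralin carbons C1–C4 (saturated ring), C4a/C8a (fusion), C5–C8 (aromatic ring); C20 is the oxygen-bearing CH2 on C1; the side chain on C4 is C1'–C5' (methyl on C1', alkene C4'=C5'). Compound numbers are those of the steps below.

## Analysis of the target

Target 28 is a tetralin whose aromatic ring carries a carboxylic acid at C6 and a phenol at C8, and whose saturated ring carries an acetoxymethyl group at C1 and a 6-methylhept-5-en-2-yl chain at C4. It has three stereocentres, C1 (R), C4 (S) and C1' (S). C1 and C4 are trans across the saturated ring, while C4 and C1' are neighbours, with C1' outside the ring and conformationally free. None of the three is next to a carbonyl group, so none can be corrected by equilibration. The sensitive groups are the primary acetate (no strong base or nucleophile late), the free phenol peri to C1 (oxidation, halogenation), and the trisubstituted alkene (no hydrogenation, strong acid or electrophilic oxidant). The hard part is the C4/C1' pair, a benzylic methine beside a methyl-bearing methine with no heteroatom to direct a reagent, together with the 1,4-trans relation to C1. A further difficulty is the arene, where C8a is flanked by substituents on both sides. The strategy rests on one feature: C4 and C1' are the α and β carbons of an E-propenyl group on C4a, C2'–C5' is a 4-methylpent-3-enyl carbanion, and C3 is an electrophilic CH2 at the end of an arm on C8a that already holds C1, C2 and C20. Bonds C1'–C2' and C3–C4 can therefore be made in one anionic operation that also closes the saturated ring.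

## Retrosynthetic reasoning

**28 back to 24 (no skeletal bond cut).** The acid is traced to an aldehyde and then to a dimethyl acetal, the acetate to a primary alcohol held as a silyl ether, and the phenol to a bulky aryl silyl ether. The order 28 ⇐ 27 ⇐ 26 ⇐ 25 ⇐ 24 follows from two needs: acetylation requires the C20 hydroxyl free and the phenol masked, and the aldehyde oxidation requires the phenol still masked. The gain is that 24 and everything before it contain neither ester, acid nor acetate at the stage where an organolithium is used.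

**24 back to 19 and 22 (cut C1'–C2' and C3–C4).** Both bonds end on the C4/C1' pair. Cutting them removes the two hardest stereocentres and the saturated ring together, and leaves C4=C1' as an E alkene and the chain as organolithium 22, made from iodide 21 and hence bromide 20. A cut at C4–C4a would demand electrophilic substitution on an arene deactivated at that carbon. A cut at C1–C8a would leave an open chain with a 1,4-stereochemical problem. The forward reaction has to add 22 to one face of the alkene with carbon going to C1', close the ring through the benzylic carbanion 23 before anything else happens to it, and deliver C4 trans to C1.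

**19 back to 17 and 18 (cut C4a–C4).** The aryl–alkenyl bond is made last before the key step from triflate 17 and boronic acid 18. This keeps the styrene out of every earlier step, and the E geometry is bought with 18.

**17 back to 14 through 16 and 15 (functional-group change at C6).** The acetal comes from the methyl ester by reduction, oxidation and acetalisation. The change is placed after C1 is set because the ester tolerates the enolate chemistry, whereas an acetal would not survive the acid used to make 6.

**14 back to 9 and 10 through 13 and 12 (cut C1–C2).** C1 is the α-carbon of an arylacetyl imide and C20 its carbonyl carbon, so an auxiliary-controlled enolate alkylation sets C1. Electrophile 10 brings C2, C3 and the chloride. A primary chloride is the one leaving group that stays inert towards an alkyllithium until a carbanion is generated next to it.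

**9 back to 6 and 7, and 6 back to 3 and 4 through 5 (cut N–acyl, then C8a–C1).** The imide comes from acid 6 and oxazolidinone 7. The aryl–CH2 bond is a palladium-catalysed coupling of aryl bromide 3 with zinc enolate 4.

**3 back to 1 through 2.** In 1 the bromine marks C8a, the ester marks C6, and the two equivalent phenols become C8–O and the C4a handle. One is triflated and the other silylated.

## Alternatives that were turned down

**Alternative 1:** The aromatic ring is taken apart at C4a–C5 and C8a–C8. This leads back to the 2-sulfinyl enone A2, which already holds C1–C4 and the side chain and would be made from (S)-citronellal A4 (its stereocentre becomes C1'), and to the 1,1-dioxygenated diene A3.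
- Forward step: a Diels–Alder reaction in which the nucleophilic CH2 terminus of A3 bonds to the enone β-carbon (C4a) and the ketene-acetal carbon bonds to the sulfinyl-bearing carbon (C8a). Loss of the sulfenic acid and collapse of the ketal then aromatise the new ring to phenol A1.
- For: C1' comes from the chiral pool and is more secure than any reagent-controlled addition. The polarity of the partners fixes the positions of ester and hydroxyl, and the reaction type is well behaved.
- Against: A1 still has a ketone at C1. C20 and the C1 stereocentre must then be built on a carbonyl that is hydrogen-bonded to the peri hydroxyl and easily enolised, and a methylenation–hydroboration sequence would have to find the 1,4-trans isomer with no nearer control element than C4. C4 in A2 must be set relative to C1' in a separate catalyst-controlled annulation, and the methyl ester must later be cleaved beside a primary acetate.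
- Comparison: stronger at C1' and no weaker at the arene, but it postpones C1 to a late, weakly controlled step. The chosen route sets C1 first with an auxiliary and then forms C1', C4 and the ring in one step.

**Alternative 2:** Both rings are opened at once, at C4a–C8a and C7–C8, to the open-chain furan–yne A6. A 2,4-disubstituted furan supplies C4a, C5, C6 and C7, and a terminal alkyne supplies C8a and C8.
- Forward step: [(Ph3P)Au]NTf2 activates the alkyne, furan C2 attacks its internal carbon, and the cyclopropyl carbenoid opens and recloses through an arene oxide, so that the furan oxygen ends as the C8 hydroxyl of A5, the allyl ester of the target.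
- For: catalytic and neutral, places the hydroxyl next to the ring fusion as required, tolerates the acetate, and A5 is one deallylation from the target. That endgame is clearly shorter than the four steps of the chosen route.
- Against: A6 must carry C1, C4 and C1' in an acyclic chain, so all three centres must be built by separate acyclic methods before a key step that creates none. The tether is an all-carbon four-atom chain without heteroatom or geminal substitution, the slowest case for this isomerisation. The furan is deactivated by its ester, and the side-chain alkene is a competing nucleophile for the gold-bound alkyne.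
- Comparison: the chosen route has the longer endgame, but it needs only one stereocentre before its key step and lets that step create the other two.

**Alternative 3:** The C1–C8a bond is disconnected as the result of a 1,2-aryl shift. This leads back to the benzocycloheptene A8, in which C20 is still a ring carbon between C8a and C1.
- Forward step: PhI(OH)OTs, in the alcohol that supplies the acetal oxygens, adds to the C20=C1 styrene bond. Aryl carbon C8a migrates from C20 to C1 with loss of the aryl iodide, and C20 leaves the ring as a dimethyl acetal, giving tetralin A7.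
- For: oxidative ring contraction of benzo-fused cycloalkenes by trivalent iodine is an established reaction type, so this key step stands on firmer ground than the cascade chosen here. The 1,4-trans product is the expected one, and C20 arrives at the aldehyde oxidation level.
- Against: the electrophilic iodine reagent would not spare the trisubstituted alkene, so the side chain must be carried truncated (a benzyl ether in A7) and completed afterwards by deprotection, oxidation and olefination. The migrating carbon C8a is para to the ester-bearing C6, which lowers its migratory aptitude and favours plain solvent addition. A seven-membered carbocycle with the C4/C1' pair in place must be made first, and the acetal of A7 unveils an epimerisable α-aryl aldehyde at C1.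
- Comparison: the safer key step but the longer synthesis on both sides of it. Its key step creates only C1, whereas the chosen step creates C4 and C1' with the complete side chain.

Key step: step 14

Remarks on the chemistry (assumptions):
- The sense of induction of (−)-sparteine is taken from simple E-β-methylstyrenes and is assumed to correspond to (S) at C1' in 19. If 19 responds with the opposite sense, (+)-sparteine would be used with no other change.
- Compounds 4, 7, 10, 18 and 20 are taken as purchased reagents. Compound 10 is otherwise made in one operation from 2-chloroethanol and Tf2O.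

## Route

Step 1
Reactants: 1 methyl 4-bromo-3,5-dihydroxybenzoate
Product: 2 methyl 4-bromo-3-hydroxy-5-{[(trifluoromethyl)sulfonyl]oxy}benzoate
Conditions: Tf2O (1.0 equiv), pyridine, CH2Cl2, −78 → 0 °C
Reagents that add atoms: triflic anhydride, O=S(=O)(OS(=O)(=O)C(F)(F)F)C(F)(F)F
Why: Sulfonylation of one of two equivalent phenols; the first triflate makes the remaining hydroxyl a poorer nucleophile, so the mono-triflate should exceed its statistical share, and unreacted 1 and the bis-triflate are separable.

Step 2
Reactants: 2 methyl 4-bromo-3-hydroxy-5-{[(trifluoromethyl)sulfonyl]oxy}benzoate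
Product: 3 methyl 4-bromo-3-{[(trifluoromethyl)sulfonyl]oxy}-5-[(triisopropylsilyl)oxy]benzoate
Conditions: i-Pr3SiOTf, 2,6-lutidine, CH2Cl2, 0 °C → rt
Reagents that add atoms: triisopropylsilyl triflate, CC(C)[Si](OS(=O)(=O)C(F)(F)F)(C(C)C)C(C)C
Why: Silylation of a hindered, electron-poor phenol with the reactive silyl triflate and a non-nucleophilic base; the triisopropylsilyl ether is chosen because it later resists alkyllithium, blocks ortho-lithiation and survives dilute acid.

Step 3
Reactants: 3 methyl 4-bromo-3-{[(trifluoromethyl)sulfonyl]oxy}-5-[(triisopropylsilyl)oxy]benzoate; 4 (2-tert-butoxy-2-oxoethyl)zinc chloride, ClZnCH2CO2t-Bu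
Product: 5 methyl 4-(2-tert-butoxy-2-oxoethyl)-3-{[(trifluoromethyl)sulfonyl]oxy}-5-[(triisopropylsilyl)oxy]benzoate
Conditions: Pd(dba)2 (5 mol %), P(t-Bu)3 (5 mol %), THF, rt → 50 °C
Reagents that add atoms: none
Why: Negishi-type α-arylation of a zinc ester enolate (Reformatsky reagent); zerovalent palladium carrying one bulky trialkylphosphine inserts into C–Br in preference to C–OTf, and the neutral zinc enolate leaves the methyl ester, the triflate and the silyl ether alone.

Step 4
Reactants: 5 methyl 4-(2-tert-butoxy-2-oxoethyl)-3-{[(trifluoromethyl)sulfonyl]oxy}-5-[(triisopropylsilyl)oxy]benzoate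
Product: 6 {4-(methoxycarbonyl)-2-{[(trifluoromethyl)sulfonyl]oxy}-6-[(triisopropylsilyl)oxy]phenyl}acetic acid
Conditions: CF3CO2H, CH2Cl2, 0 °C → rt
Reagents that add atoms: none
Why: Acidolysis of the tert-butyl ester through the tert-butyl cation; the methyl ester, the aryl triflate and the hindered aryl silyl ether are stable to anhydrous acid for the time needed.

Step 5
Reactants: 6 {4-(methoxycarbonyl)-2-{[(trifluoromethyl)sulfonyl]oxy}-6-[(triisopropylsilyl)oxy]phenyl}acetic acid; 7 (R)-4-benzyloxazolidin-2-one
Product: 9 methyl 4-{2-[(4R)-4-benzyl-2-oxo-1,3-oxazolidin-3-yl]-2-oxoethyl}-3-{[(trifluoromethyl)sulfonyl]oxy}-5-[(triisopropylsilyl)oxy]benzoate, via mixed pivalic anhydride 8 (not isolated)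
Conditions: t-BuCOCl, Et3N, THF, −20 °C; then 7, LiCl, −20 °C → rt
Reagents that add atoms: none
Why: N-acylation of the oxazolidinone through a mixed anhydride, which is attacked at the less hindered arylacetyl carbonyl; LiCl and Et3N activate the N–H, so no strong base meets the triflate or the ester.

Step 6
Reactants: 9 methyl 4-{2-[(4R)-4-benzyl-2-oxo-1,3-oxazolidin-3-yl]-2-oxoethyl}-3-{[(trifluoromethyl)sulfonyl]oxy}-5-[(triisopropylsilyl)oxy]benzoate; 10 2-chloroethyl trifluoromethanesulfonate
Product: 12 methyl 4-{(2R)-1-[(4R)-4-benzyl-2-oxo-1,3-oxazolidin-3-yl]-4-chloro-1-oxobutan-2-yl}-3-{[(trifluoromethyl)sulfonyl]oxy}-5-[(triisopropylsilyl)oxy]benzoate, via sodium Z-enolate 11 (not isolated)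
Conditions: NaN(SiMe3)2 (1.0 equiv), THF, −78 °C; then 10 (1.5 equiv), −78 → −40 °C
Reagents that add atoms: none
Why: Evans alkylation: the chelated Z-enolate 11 is attacked on the face opposite the benzyl group of the (R)-auxiliary, which gives (R) at C1 (aryl outranks the new chloroethyl group); a primary triflate is reactive enough for this stabilised enolate at low temperature, and the chloride is not touched.

Step 7
Reactants: 12 methyl 4-{(2R)-1-[(4R)-4-benzyl-2-oxo-1,3-oxazolidin-3-yl]-4-chloro-1-oxobutan-2-yl}-3-{[(trifluoromethyl)sulfonyl]oxy}-5-[(triisopropylsilyl)oxy]benzoate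
Product: 13 methyl 4-[(2R)-4-chloro-1-hydroxybutan-2-yl]-3-{[(trifluoromethyl)sulfonyl]oxy}-5-[(triisopropylsilyl)oxy]benzoate
Conditions: NaBH4, THF–H2O (4:1), 0 °C → rt
Reagents that add atoms: none
Why: Reductive removal of the auxiliary by borohydride at the exocyclic imide carbonyl; the methyl ester, triflate and chloride are inert, the medium is not basic enough to epimerise C1, and 7 is recovered.

Step 8
Reactants: 13 methyl 4-[(2R)-4-chloro-1-hydroxybutan-2-yl]-3-{[(trifluoromethyl)sulfonyl]oxy}-5-[(triisopropylsilyl)oxy]benzoate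
Product: 14 methyl 4-[(2R)-1-{[tert-butyl(dimethyl)silyl]oxy}-4-chlorobutan-2-yl]-3-{[(trifluoromethyl)sulfonyl]oxy}-5-[(triisopropylsilyl)oxy]benzoate
Conditions: t-BuMe2SiCl, imidazole, DMF, rt
Reagents that add atoms: tert-butyldimethylsilyl chloride, CC(C)(C)[Si](C)(C)Cl
Why: Standard silylation of a primary alcohol; imidazole is too weak a base to close the chloro alcohol to a tetrahydrofuran.

Step 9
Reactants: 14 methyl 4-[(2R)-1-{[tert-butyl(dimethyl)silyl]oxy}-4-chlorobutan-2-yl]-3-{[(trifluoromethyl)sulfonyl]oxy}-5-[(triisopropylsilyl)oxy]benzoate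
Product: 15 {4-[(2R)-1-{[tert-butyl(dimethyl)silyl]oxy}-4-chlorobutan-2-yl]-3-{[(trifluoromethyl)sulfonyl]oxy}-5-[(triisopropylsilyl)oxy]phenyl}methanol
Conditions: i-Bu2AlH (2.5 equiv), CH2Cl2, −78 °C; aq. potassium sodium tartrate
Reagents that add atoms: none
Why: Hydride reduction of the aryl ester to the benzylic alcohol; aryl triflate, alkyl chloride and both silyl ethers are stable to the aluminium hydride at low temperature.

Step 10
Reactants: 15 {4-[(2R)-1-{[tert-butyl(dimethyl)silyl]oxy}-4-chlorobutan-2-yl]-3-{[(trifluoromethyl)sulfonyl]oxy}-5-[(triisopropylsilyl)oxy]phenyl}methanol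
Product: 16 4-[(2R)-1-{[tert-butyl(dimethyl)silyl]oxy}-4-chlorobutan-2-yl]-3-{[(trifluoromethyl)sulfonyl]oxy}-5-[(triisopropylsilyl)oxy]benzaldehyde
Conditions: MnO2, CH2Cl2, rt
Reagents that add atoms: none
Why: Selective oxidation of a benzylic alcohol on the surface of manganese dioxide, which stops at the aldehyde and needs no acid or base.

Step 11
Reactants: 16 4-[(2R)-1-{[tert-butyl(dimethyl)silyl]oxy}-4-chlorobutan-2-yl]-3-{[(trifluoromethyl)sulfonyl]oxy}-5-[(triisopropylsilyl)oxy]benzaldehyde
Product: 17 2-[(2R)-1-{[tert-butyl(dimethyl)silyl]oxy}-4-chlorobutan-2-yl]-5-(dimethoxymethyl)-3-[(triisopropylsilyl)oxy]phenyl trifluoromethanesulfonate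
Conditions: MeOSiMe3 (2.5 equiv), Me3SiOTf (5 mol %), CH2Cl2, −78 °C; pyridine quench
Reagents that add atoms: methoxytrimethylsilane, CO[Si](C)(C)C
Why: Aprotic acetalisation under silyl triflate catalysis (Noyori conditions) through the oxocarbenium ion; the primary silyl ether, which would be lost in methanolic acid, is untouched at −78 °C.

Step 12
Reactants: 17 2-[(2R)-1-{[tert-butyl(dimethyl)silyl]oxy}-4-chlorobutan-2-yl]-5-(dimethoxymethyl)-3-[(triisopropylsilyl)oxy]phenyl trifluoromethanesulfonate; 18 (E)-prop-1-enylboronic acid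
Product: 19 tert-butyl{(2R)-4-chloro-2-[4-(dimethoxymethyl)-2-[(1E)-prop-1-en-1-yl]-6-[(triisopropylsilyl)oxy]phenyl]butoxy}dimethylsilane
Conditions: Pd(OAc)2 (5 mol %), SPhos (10 mol %), K3PO4, THF–H2O (10:1), 60 °C
Reagents that add atoms: none
Why: Suzuki–Miyaura coupling with retention of the E geometry of 18; the electron-rich biaryl phosphine promotes insertion into the hindered triflate, the primary alkyl chloride does not add to zerovalent palladium under these conditions, and the acetal is stable to base.

Step 13
Reactants: 20 5-bromo-2-methylpent-2-ene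
Product: 21 5-iodo-2-methylpent-2-ene
Conditions: NaI, acetone, reflux
Reagents that add atoms: sodium iodide, [Na+].[I-]
Why: Finkelstein exchange driven by precipitation of NaBr; the primary iodide undergoes clean lithium–iodine exchange in the next step, which the bromide would not.

Step 14
Reactants: 19 tert-butyl{(2R)-4-chloro-2-[4-(dimethoxymethyl)-2-[(1E)-prop-1-en-1-yl]-6-[(triisopropylsilyl)oxy]phenyl]butoxy}dimethylsilane; 21 5-iodo-2-methylpent-2-ene
Product: 24 tert-butyl{[(1R,4S)-6-(dimethoxymethyl)-4-[(2S)-6-methylhept-5-en-2-yl]-8-[(triisopropylsilyl)oxy]-1,2,3,4-tetrahydronaphthalen-1-yl]methoxy}dimethylsilane, via 4-methylpent-3-enyllithium 22 (not isolated), via benzylic lithium 23 (not isolated)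
Conditions: 21 (2.2 equiv), t-BuLi (4.4 equiv), pentane–Et2O (3:2), −78 °C → rt; solvents replaced by cumene; (−)-sparteine (2.4 equiv); 19, −30 → 0 °C; then THF, 0 °C → rt; MeOH
Reagents that add atoms: none
Why: Proposed new method: the sparteine-bound primary alkyllithium 22 should add syn across the E-propenyl double bond of 19, carbon to the methyl-bearing C1' and lithium to benzylic C4, since only this regiochemistry gives an aryl-stabilised carbanion; the closest known reaction type is the sparteine-mediated enantioselective carbolithiation of E-β-alkylstyrenes by alkyllithiums with intermolecular trapping of the benzylic lithium, and here the trap is built into the ortho arm. The benzylic lithium 23 then displaces the primary chloride at C3 in a 6-exo-tet SN2 closure, an alkylation in which the carbanion and its aryl group lie inside the forming ring and which is geometrically feasible for a six-membered ring, so that C3–C4 and the saturated ring are formed. C1' is set by the chiral diamine, which selects the alkene face in the addition; the existing C1 centre sits on an arm that places its two branches on opposite faces of the arene and should offer little bias of its own. C4 is not fixed by the syn addition, because a secondary benzylic lithium without a chelating group inverts readily; it should be fixed in the ring closure, through the half-chair in which the C1 silyloxymethyl group is pseudoaxial (away from the peri silyl ether on C8) and the branched side chain on C4 is also pseudoaxial (away from the peri C5–H), which is the 1,4-trans arrangement. The step needs the styrene to be the only site that reacts with 22: the chloride is inert to alkyllithiums at these temperatures, the carboxyl carbon is an acetal, both oxygens are silylated and the bulky aryl silyl ether suppresses ortho-lithiation at C7, and the C1–H bond lies in the arene plane between two ortho substituents and is therefore not benzylically acidic. The C8 silyl ether is meta to C4a and does not destabilise the benzylic carbanion, and THF is added only after the addition is complete so that it speeds the ring closure without opening an unligated pathway for the face-selective step.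

Step 15
Reactants: 24 tert-butyl{[(1R,4S)-6-(dimethoxymethyl)-4-[(2S)-6-methylhept-5-en-2-yl]-8-[(triisopropylsilyl)oxy]-1,2,3,4-tetrahydronaphthalen-1-yl]methoxy}dimethylsilane
Product: 25 (5R,8S)-5-(hydroxymethyl)-8-[(2S)-6-methylhept-5-en-2-yl]-4-[(triisopropylsilyl)oxy]-5,6,7,8-tetrahydronaphthalene-2-carbaldehyde
Conditions: 1 M aq. HCl, THF, rt
Reagents that add atoms: water, O
Why: Aqueous acid hydrolyses the aryl dimethyl acetal and the primary alkyl silyl ether; the hindered aryl triisopropylsilyl ether and the trisubstituted alkene are stable to dilute acid at room temperature.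

Step 16
Reactants: 25 (5R,8S)-5-(hydroxymethyl)-8-[(2S)-6-methylhept-5-en-2-yl]-4-[(triisopropylsilyl)oxy]-5,6,7,8-tetrahydronaphthalene-2-carbaldehyde
Product: 26 [(1R,4S)-6-formyl-4-[(2S)-6-methylhept-5-en-2-yl]-8-[(triisopropylsilyl)oxy]-1,2,3,4-tetrahydronaphthalen-1-yl]methyl acetate
Conditions: Ac2O, pyridine, DMAP (cat.), CH2Cl2, 0 °C → rt
Reagents that add atoms: acetic anhydride, CC(=O)OC(C)=O
Why: Nucleophile-catalysed acylation of the primary alcohol; no alkoxide is formed, so the silyl group should not migrate from the C8 oxygen to the nearby C20 oxygen.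

Step 17
Reactants: 26 [(1R,4S)-6-formyl-4-[(2S)-6-methylhept-5-en-2-yl]-8-[(triisopropylsilyl)oxy]-1,2,3,4-tetrahydronaphthalen-1-yl]methyl acetate
Product: 27 (5R,8S)-5-(acetoxymethyl)-8-[(2S)-6-methylhept-5-en-2-yl]-4-[(triisopropylsilyl)oxy]-5,6,7,8-tetrahydronaphthalene-2-carboxylic acid
Conditions: NaClO2, NaH2PO4, 2-methylbut-2-ene (excess), t-BuOH–H2O, 0 °C → rt
Reagents that add atoms: sodium chlorite, [Na+].[O-]Cl=O
Why: Pinnick oxidation of the aryl aldehyde; the hypochlorous acid released is trapped by the excess scavenger alkene, which protects the side-chain alkene, and the phenol is still silylated so the ring is not chlorinated.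

Step 18
Reactants: 27 (5R,8S)-5-(acetoxymethyl)-8-[(2S)-6-methylhept-5-en-2-yl]-4-[(triisopropylsilyl)oxy]-5,6,7,8-tetrahydronaphthalene-2-carboxylic acid
Product: 28 (5R,8S)-5-(acetoxymethyl)-4-hydroxy-8-[(2S)-6-methylhept-5-en-2-yl]-5,6,7,8-tetrahydronaphthalene-2-carboxylic acid (target; C1 R, C4 S, C1' S in the tetralin numbering)
Conditions: HF·pyridine, pyridine, THF, 0 °C → rt
Reagents that add atoms: none
Why: Fluoride cleavage of the aryl silyl ether in a buffered, weakly acidic medium that leaves the acetate, the acid and the alkene unchanged.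

## Compound list

1 | methyl 4-bromo-3,5-dihydroxybenzoate | COC(=O)c1cc(O)c(Br)c(O)c1 | starting material
2 | methyl 4-bromo-3-hydroxy-5-{[(trifluoromethyl)sulfonyl]oxy}benzoate | COC(=O)c1cc(O)c(Br)c(OS(=O)(=O)C(F)(F)F)c1 | intermediate
3 | methyl 4-bromo-3-{[(trifluoromethyl)sulfonyl]oxy}-5-[(triisopropylsilyl)oxy]benzoate | COC(=O)c1cc(OS(=O)(=O)C(F)(F)F)c(Br)c(O[Si](C(C)C)(C(C)C)C(C)C)c1 | intermediate
4 | (2-tert-butoxy-2-oxoethyl)zinc chloride | CC(C)(C)OC(=O)C[Zn]Cl | starting material
5 | methyl 4-(2-tert-butoxy-2-oxoethyl)-3-{[(trifluoromethyl)sulfonyl]oxy}-5-[(triisopropylsilyl)oxy]benzoate | COC(=O)c1cc(OS(=O)(=O)C(F)(F)F)c(CC(=O)OC(C)(C)C)c(O[Si](C(C)C)(C(C)C)C(C)C)c1 | intermediate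
6 | {4-(methoxycarbonyl)-2-{[(trifluoromethyl)sulfonyl]oxy}-6-[(triisopropylsilyl)oxy]phenyl}acetic acid | COC(=O)c1cc(OS(=O)(=O)C(F)(F)F)c(CC(=O)O)c(O[Si](C(C)C)(C(C)C)C(C)C)c1 | intermediate
7 | (R)-4-benzyloxazolidin-2-one | O=C1N[C@H](Cc2ccccc2)CO1 | starting material
8 | mixed anhydride of 6 with pivalic acid | COC(=O)c1cc(OS(=O)(=O)C(F)(F)F)c(CC(=O)OC(=O)C(C)(C)C)c(O[Si](C(C)C)(C(C)C)C(C)C)c1 | intermediate (not isolated)
9 | methyl 4-{2-[(4R)-4-benzyl-2-oxo-1,3-oxazolidin-3-yl]-2-oxoethyl}-3-{[(trifluoromethyl)sulfonyl]oxy}-5-[(triisopropylsilyl)oxy]benzoate | COC(=O)c1cc(OS(=O)(=O)C(F)(F)F)c(CC(=O)N2[C@H](Cc3ccccc3)COC2=O)c(O[Si](C(C)C)(C(C)C)C(C)C)c1 | intermediate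
10 | 2-chloroethyl trifluoromethanesulfonate | ClCCOS(=O)(=O)C(F)(F)F | starting material
11 | sodium Z-enolate of imide 9 | COC(=O)c1cc(OS(=O)(=O)C(F)(F)F)c(/C=C(\[O-])N2[C@H](Cc3ccccc3)COC2=O)c(O[Si](C(C)C)(C(C)C)C(C)C)c1.[Na+] | intermediate (not isolated)
12 | methyl 4-{(2R)-1-[(4R)-4-benzyl-2-oxo-1,3-oxazolidin-3-yl]-4-chloro-1-oxobutan-2-yl}-3-{[(trifluoromethyl)sulfonyl]oxy}-5-[(triisopropylsilyl)oxy]benzoate | COC(=O)c1cc(OS(=O)(=O)C(F)(F)F)c([C@@H](CCCl)C(=O)N2[C@H](Cc3ccccc3)COC2=O)c(O[Si](C(C)C)(C(C)C)C(C)C)c1 | intermediate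
13 | methyl 4-[(2R)-4-chloro-1-hydroxybutan-2-yl]-3-{[(trifluoromethyl)sulfonyl]oxy}-5-[(triisopropylsilyl)oxy]benzoate | COC(=O)c1cc(OS(=O)(=O)C(F)(F)F)c([C@@H](CCCl)CO)c(O[Si](C(C)C)(C(C)C)C(C)C)c1 | intermediate
14 | methyl 4-[(2R)-1-{[tert-butyl(dimethyl)silyl]oxy}-4-chlorobutan-2-yl]-3-{[(trifluoromethyl)sulfonyl]oxy}-5-[(triisopropylsilyl)oxy]benzoate | COC(=O)c1cc(OS(=O)(=O)C(F)(F)F)c([C@@H](CCCl)CO[Si](C)(C)C(C)(C)C)c(O[Si](C(C)C)(C(C)C)C(C)C)c1 | intermediate
15 | {4-[(2R)-1-{[tert-butyl(dimethyl)silyl]oxy}-4-chlorobutan-2-yl]-3-{[(trifluoromethyl)sulfonyl]oxy}-5-[(triisopropylsilyl)oxy]phenyl}methanol | OCc1cc(OS(=O)(=O)C(F)(F)F)c([C@@H](CCCl)CO[Si](C)(C)C(C)(C)C)c(O[Si](C(C)C)(C(C)C)C(C)C)c1 | intermediate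
16 | 4-[(2R)-1-{[tert-butyl(dimethyl)silyl]oxy}-4-chlorobutan-2-yl]-3-{[(trifluoromethyl)sulfonyl]oxy}-5-[(triisopropylsilyl)oxy]benzaldehyde | O=Cc1cc(OS(=O)(=O)C(F)(F)F)c([C@@H](CCCl)CO[Si](C)(C)C(C)(C)C)c(O[Si](C(C)C)(C(C)C)C(C)C)c1 | intermediate
17 | 2-[(2R)-1-{[tert-butyl(dimethyl)silyl]oxy}-4-chlorobutan-2-yl]-5-(dimethoxymethyl)-3-[(triisopropylsilyl)oxy]phenyl trifluoromethanesulfonate | COC(OC)c1cc(OS(=O)(=O)C(F)(F)F)c([C@@H](CCCl)CO[Si](C)(C)C(C)(C)C)c(O[Si](C(C)C)(C(C)C)C(C)C)c1 | intermediate
18 | (E)-prop-1-enylboronic acid | C/C=C/B(O)O | starting material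
19 | tert-butyl{(2R)-4-chloro-2-[4-(dimethoxymethyl)-2-[(1E)-prop-1-en-1-yl]-6-[(triisopropylsilyl)oxy]phenyl]butoxy}dimethylsilane | CC(C)(C)[Si](C)(C)OC[C@@H](c1c(/C=C/C)cc(C(OC)OC)cc1O[Si](C(C)C)(C(C)C)C(C)C)CCCl | intermediate
20 | 5-bromo-2-methylpent-2-ene | CC(C)=CCCBr | starting material
21 | 5-iodo-2-methylpent-2-ene | CC(C)=CCCI | intermediate
22 | 4-methylpent-3-enyllithium | [Li]CCC=C(C)C | intermediate (not isolated)
23 | [(2S)-1-{2-[(2R)-1-{[tert-butyl(dimethyl)silyl]oxy}-4-chlorobutan-2-yl]-5-(dimethoxymethyl)-3-[(triisopropylsilyl)oxy]phenyl}-2,6-dimethylhept-5-en-1-yl]lithium (C4 configurationally mobile) | CC(C)(C)[Si](C)(C)OC[C@@H](c1c(C([Li])[C@@H](C)CCC=C(C)C)cc(C(OC)OC)cc1O[Si](C(C)C)(C(C)C)C(C)C)CCCl | intermediate (not isolated)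
24 | tert-butyl{[(1R,4S)-6-(dimethoxymethyl)-4-[(2S)-6-methylhept-5-en-2-yl]-8-[(triisopropylsilyl)oxy]-1,2,3,4-tetrahydronaphthalen-1-yl]methoxy}dimethylsilane | CC(C)(C)[Si](C)(C)OC[C@@H]1CC[C@@H]([C@@H](C)CCC=C(C)C)c2cc(C(OC)OC)cc(O[Si](C(C)C)(C(C)C)C(C)C)c21 | intermediate
25 | (5R,8S)-5-(hydroxymethyl)-8-[(2S)-6-methylhept-5-en-2-yl]-4-[(triisopropylsilyl)oxy]-5,6,7,8-tetrahydronaphthalene-2-carbaldehyde | OC[C@@H]1CC[C@@H]([C@@H](C)CCC=C(C)C)c2cc(C=O)cc(O[Si](C(C)C)(C(C)C)C(C)C)c21 | intermediate
26 | [(1R,4S)-6-formyl-4-[(2S)-6-methylhept-5-en-2-yl]-8-[(triisopropylsilyl)oxy]-1,2,3,4-tetrahydronaphthalen-1-yl]methyl acetate | CC(=O)OC[C@@H]1CC[C@@H]([C@@H](C)CCC=C(C)C)c2cc(C=O)cc(O[Si](C(C)C)(C(C)C)C(C)C)c21 | intermediate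
27 | (5R,8S)-5-(acetoxymethyl)-8-[(2S)-6-methylhept-5-en-2-yl]-4-[(triisopropylsilyl)oxy]-5,6,7,8-tetrahydronaphthalene-2-carboxylic acid | CC(=O)OC[C@@H]1CC[C@@H]([C@@H](C)CCC=C(C)C)c2cc(C(=O)O)cc(O[Si](C(C)C)(C(C)C)C(C)C)c21 | intermediate
28 | (5R,8S)-5-(acetoxymethyl)-4-hydroxy-8-[(2S)-6-methylhept-5-en-2-yl]-5,6,7,8-tetrahydronaphthalene-2-carboxylic acid | CC(=O)OC[C@@H]1CC[C@@H]([C@@H](C)CCC=C(C)C)c2cc(C(=O)O)cc(O)c21 | target

## Step count and least certain steps

Total: 18 steps. Longest linear sequence: 17 steps (steps 1–12, then 14–18); step 13 is a one-step side branch that supplies 21.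

**Step 14 (key step, proposed new method).** Three things may go wrong.
- The face selectivity at C1' may be eroded. The ortho arm twists the propenyl group out of conjugation and slows the ligand-bound pathway relative to unligated background addition, and the diamine may be mismatched with the C1 centre.
- The ring closure may be unselective at C4, because the trans preference rests only on two peri interactions acting on a configurationally mobile carbanion.
- Allylic deprotonation of the propenyl methyl group, or slow chloride displacement, would leave open-chain material after the quench.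

The fallback uses known chemistry only. It takes C1' from the chiral pool and replaces the unstabilised benzylic lithium by a nitrile-stabilised anion. It sets out from triflate 17 and returns at 24. Palladium-catalysed α-arylation of (3S)-3,7-dimethyloct-6-enenitrile F1 with 17 (Pd(OAc)2, BINAP, NaN(SiMe3)2, toluene) would give the open-chain α-aryl nitrile F2. Deprotonation of F2 (KN(SiMe3)2, THF) and intramolecular alkylation of the planar nitrile anion by the chloride would give the C4-cyano tetralin F3. This closure should go through the same half-chair, with the slim nitrile beside C5–H and the side chain pseudoaxial and trans to the C1 group. i-Bu2AlH would then convert the nitrile into the C4-formyl tetralin F4, and stoichiometric RhCl(PPh3)3 would remove the formyl group with retention at C4 to give 24.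

**Step 6 (auxiliary alkylation with triflate 10).** The hard triflate may alkylate the delocalised enolate on oxygen. Carbon alkylation at the doubly ortho-flanked centre may be slow enough for the enolate to decompose. Proton transfer from product to enolate would let the γ-chloro imide close to a cyclopropane.

The fallback uses a softer, more reactive electrophile and installs the chloride later. It sets out from 9 (through enolate 11) and returns at 16. Alkylation with tert-butyl bromoacetate would give the succinate-type imide F5. NaBH4 in aqueous THF would give the hydroxy ester F6, and silylation would give the silyl ether F7. i-Bu2AlH would reduce both esters to the diol F8. MnO2 would oxidise only the benzylic alcohol to the hydroxy aldehyde F9, and PPh3/CCl4 would turn the remaining primary alcohol into the chloride of 16.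

**Step 3 (zinc enolate arylation).** Insertion of palladium into the C–OTf bond may compete, or insertion into the C–Br bond between two ortho oxygen substituents may fail.

The fallback removes the triflate from the coupling step. It sets out from 1 and returns at 5. Mono-silylation of 1 (i-Pr3SiCl, imidazole) would give the bromophenol F10. Coupling of F10 with an excess of 4 under the same catalyst (the free hydroxyl is tolerated as its zinc phenoxide) would give the phenol ester F11, and triflation of F11 (Tf2O, pyridine) would give 5.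

**Step 12 (Suzuki coupling).** Under warm aqueous base the hindered triflate may hydrolyse, or the aryl silyl ether may be lost, before transmetalation occurs.

The fallback is a base-free coupling of a different organometal. It sets out from 17 and gives 19 directly: Stille coupling with tributyl[(1E)-prop-1-en-1-yl]stannane (Pd(PPh3)4, LiCl, dioxane, 90 °C), which makes no new intermediate.

**Step 7 (reductive removal of the auxiliary).** Hydride may attack the ring carbonyl of the oxazolidinone, because the exocyclic carbonyl is shielded by the 2,6-disubstituted aryl group; the ring would then open instead of the auxiliary being released.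

The fallback sets out from 12 and returns at 13. Cleavage with LiOH/H2O2 (THF–H2O, 0 °C), where the hydroperoxide anion selects the exocyclic carbonyl, would give the (2R)-2-aryl-4-chlorobutanoic acid F12. BH3·SMe2 would then reduce the acid to 13 without touching the methyl ester.

## Further compounds

F1 | step 14 | (3S)-3,7-dimethyloct-6-enenitrile | N#CC[C@@H](C)CCC=C(C)C
F2 | step 14 | (3S)-2-{2-[(2R)-1-{[tert-butyl(dimethyl)silyl]oxy}-4-chlorobutan-2-yl]-5-(dimethoxymethyl)-3-[(triisopropylsilyl)oxy]phenyl}-3,7-dimethyloct-6-enenitrile (mixture at C2) | CC(C)(C)[Si](C)(C)OC[C@@H](c1c(C(C#N)[C@@H](C)CCC=C(C)C)cc(C(OC)OC)cc1O[Si](C(C)C)(C(C)C)C(C)C)CCCl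
F3 | step 14 | (1R,4R)-4-({[tert-butyl(dimethyl)silyl]oxy}methyl)-7-(dimethoxymethyl)-1-[(2S)-6-methylhept-5-en-2-yl]-5-[(triisopropylsilyl)oxy]-1,2,3,4-tetrahydronaphthalene-1-carbonitrile | CC(C)(C)[Si](C)(C)OC[C@@H]1CC[C@@](C#N)([C@@H](C)CCC=C(C)C)c2cc(C(OC)OC)cc(O[Si](C(C)C)(C(C)C)C(C)C)c21
F4 | step 14 | (1R,4R)-4-({[tert-butyl(dimethyl)silyl]oxy}methyl)-7-(dimethoxymethyl)-1-[(2S)-6-methylhept-5-en-2-yl]-5-[(triisopropylsilyl)oxy]-1,2,3,4-tetrahydronaphthalene-1-carbaldehyde | CC(C)(C)[Si](C)(C)OC[C@@H]1CC[C@@](C=O)([C@@H](C)CCC=C(C)C)c2cc(C(OC)OC)cc(O[Si](C(C)C)(C(C)C)C(C)C)c21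
F5 | step 6 | methyl 4-{(2R)-1-[(4R)-4-benzyl-2-oxo-1,3-oxazolidin-3-yl]-4-tert-butoxy-1,4-dioxobutan-2-yl}-3-{[(trifluoromethyl)sulfonyl]oxy}-5-[(triisopropylsilyl)oxy]benzoate | COC(=O)c1cc(OS(=O)(=O)C(F)(F)F)c([C@@H](CC(=O)OC(C)(C)C)C(=O)N2[C@H](Cc3ccccc3)COC2=O)c(O[Si](C(C)C)(C(C)C)C(C)C)c1
F6 | step 6 | methyl 4-[(2R)-4-tert-butoxy-1-hydroxy-4-oxobutan-2-yl]-3-{[(trifluoromethyl)sulfonyl]oxy}-5-[(triisopropylsilyl)oxy]benzoate | COC(=O)c1cc(OS(=O)(=O)C(F)(F)F)c([C@@H](CC(=O)OC(C)(C)C)CO)c(O[Si](C(C)C)(C(C)C)C(C)C)c1
F7 | step 6 | methyl 4-[(2R)-4-tert-butoxy-1-{[tert-butyl(dimethyl)silyl]oxy}-4-oxobutan-2-yl]-3-{[(trifluoromethyl)sulfonyl]oxy}-5-[(triisopropylsilyl)oxy]benzoate | COC(=O)c1cc(OS(=O)(=O)C(F)(F)F)c([C@@H](CC(=O)OC(C)(C)C)CO[Si](C)(C)C(C)(C)C)c(O[Si](C(C)C)(C(C)C)C(C)C)c1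
F8 | step 6 | (3R)-4-{[tert-butyl(dimethyl)silyl]oxy}-3-{4-(hydroxymethyl)-2-{[(trifluoromethyl)sulfonyl]oxy}-6-[(triisopropylsilyl)oxy]phenyl}butan-1-ol | OCc1cc(OS(=O)(=O)C(F)(F)F)c([C@@H](CCO)CO[Si](C)(C)C(C)(C)C)c(O[Si](C(C)C)(C(C)C)C(C)C)c1
F9 | step 6 | 4-[(2R)-1-{[tert-butyl(dimethyl)silyl]oxy}-4-hydroxybutan-2-yl]-3-{[(trifluoromethyl)sulfonyl]oxy}-5-[(triisopropylsilyl)oxy]benzaldehyde | O=Cc1cc(OS(=O)(=O)C(F)(F)F)c([C@@H](CCO)CO[Si](C)(C)C(C)(C)C)c(O[Si](C(C)C)(C(C)C)C(C)C)c1
F10 | step 3 | methyl 4-bromo-3-hydroxy-5-[(triisopropylsilyl)oxy]benzoate | COC(=O)c1cc(O)c(Br)c(O[Si](C(C)C)(C(C)C)C(C)C)c1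
F11 | step 3 | methyl 4-(2-tert-butoxy-2-oxoethyl)-3-hydroxy-5-[(triisopropylsilyl)oxy]benzoate | COC(=O)c1cc(O)c(CC(=O)OC(C)(C)C)c(O[Si](C(C)C)(C(C)C)C(C)C)c1
F0 | step 12 | none | none
F12 | step 7 | (2R)-4-chloro-2-{4-(methoxycarbonyl)-2-{[(trifluoromethyl)sulfonyl]oxy}-6-[(triisopropylsilyl)oxy]phenyl}butanoic acid | COC(=O)c1cc(OS(=O)(=O)C(F)(F)F)c([C@@H](CCCl)C(=O)O)c(O[Si](C(C)C)(C(C)C)C(C)C)c1
A1 | alternative 1 | methyl (8S)-4-hydroxy-8-[(2S)-6-methylhept-5-en-2-yl]-5-oxo-5,6,7,8-tetrahydronaphthalene-2-carboxylate | O=C1CC[C@@H]([C@@H](C)CCC=C(C)C)c2cc(C(=O)OC)cc(O)c21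
A2 | alternative 1 | (4S)-4-[(2S)-6-methylhept-5-en-2-yl]-2-(phenylsulfinyl)cyclohex-2-en-1-one | O=C1CC[C@@H]([C@@H](C)CCC=C(C)C)C=C1S(=O)c1ccccc1
A3 | alternative 1 | methyl 4-methoxy-2-methylidene-4-[(trimethylsilyl)oxy]but-3-enoate | C=C(C(=O)OC)C=C(OC)O[Si](C)(C)C
A4 | alternative 1 | (3S)-3,7-dimethyloct-6-enal ((S)-citronellal) | C[C@@H](CCC=C(C)C)CC=O
A5 | alternative 2 | prop-2-en-1-yl (5R,8S)-5-(acetoxymethyl)-4-hydroxy-8-[(2S)-6-methylhept-5-en-2-yl]-5,6,7,8-tetrahydronaphthalene-2-carboxylate | CC(=O)OC[C@@H]1CC[C@@H]([C@@H](C)CCC=C(C)C)c2cc(C(=O)OCC=C)cc(O)c21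
A6 | alternative 2 | prop-2-en-1-yl 5-[(3R,6S,7S)-3-(acetoxymethyl)-7,11-dimethyldodec-10-en-1-yn-6-yl]furan-3-carboxylate | C#C[C@H](COC(C)=O)CC[C@@H]([C@@H](C)CCC=C(C)C)c1cc(C(=O)OCC=C)co1
A7 | alternative 3 | 2-(trimethylsilyl)ethyl (5R,8S)-8-[(2S)-5-(benzyloxy)pentan-2-yl]-5-(dimethoxymethyl)-4-[(triisopropylsilyl)oxy]-5,6,7,8-tetrahydronaphthalene-2-carboxylate | COC(OC)[C@@H]1CC[C@@H]([C@@H](C)CCCOCc3ccccc3)c2cc(C(=O)OCC[Si](C)(C)C)cc(O[Si](C(C)C)(C(C)C)C(C)C)c21
A8 | alternative 3 | 2-(trimethylsilyl)ethyl (5S)-5-[(2S)-5-(benzyloxy)pentan-2-yl]-1-[(triisopropylsilyl)oxy]-6,7-dihydro-5H-benzo[7]annulene-3-carboxylate | CC(C)[Si](Oc1cc(C(=O)OCC[Si](C)(C)C)cc2c1C=CCC[C@H]2[C@@H](C)CCCOCc1ccccc1)(C(C)C)C(C)C
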